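The question was how far the flask would have gone by 12 min, so I asked first where it would stop, and then whether it would get there in time.

in all of them: free catalyst 7.6 mM
- ochre: left-handed substrate 0.66 M; right-handed substrate 0.66 M; partner 0.33 M; run made earlier
- flask: left-handed substrate 0.33 M; right-handed substrate 0.33 M; partner 0.330 M; time 12 min

ochre run (percent of the left-handed substrate and right-handed substrate together charged)

| time / s | left-handed substrate / % | right-handed substrate / % | left-handed product / % |
|---|---|---|---|
| 12.0 | 48.2 | 49.4 | 1.8 |
| 25.0 | 48.0 | 49.3 | 3.3 |
| 40.0 | 46.2 | 48.7 | 2.9 |
| 50.0 | 45.2 | 48.2 | 3.9 |
| 60.0 | 45.5 | 47.3 | 5.5 |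
| 80.0 | 44.1 | 48.2 | 6.1 |

(readings scatter by 0.5 percentage points)

1. part of the left-handed substrate and right-handed substrate charged together that has reacted at 12 min
2. excess of left-handed product over right-handed product in the product at 12 min
3. excess of right-handed substrate over left-handed substrate among what is left of the two at 12 min

- free catalyst is single-handed; left-handed substrate and right-handed substrate are mirror images of each other, charged as a racemate, each of them at the stated concentration
- an excess is below zero if the other one leads

The ochre run is the near neighbour of the flask: it has the same partner and the same free catalyst, but twice the substrate. Its two substrates together had lost 5.10 % of their charge by 40.0 s and 7.70 % by 80.0 s. The second stretch therefore added about half of what the first had added. If each stretch keeps shrinking by that ratio, the gains sum to a reach: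

reach = first gain squared / (first gain − second gain) = 10.4 % of the charge

This is a reading, and it carries the scatter of 0.5 percentage points on each value. Substrate did not look like the brake at 10.4 % of its charge, and that reach asks for 41.6 % of the partner's charge, less than was there. So I looked to the catalyst, and my carried quantity was the turnovers per catalyst charged (turnover number), the substrate reacted over the catalyst charged:

N = reach / catalyst as a fraction of the substrate charge = 10.4 % / 0.576 % = 18.1

The flask charges catalyst at 1.15 % of its substrate. I carried N over unchanged, though less substrate might lower it:

c = N × 1.15 % = 20.8 %

At that pace 12 min is 18.0 stretches, so the flask should be read near its end.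

The forecast said otherwise, on the ground “I assume the rate is first order in each substrate and in the partner”. It gave c 37 %, eP 36 % and eS 21 %, a c above my 20.8 %.

The flask gave c 20.6 %, eP 37.1 % and eS 9.65 %.

    partner + free catalyst + left-handed substrate → free catalyst + left-handed product (k = 1.10 M⁻² s⁻¹)
    partner + free catalyst + right-handed substrate → free catalyst + right-handed product (k = 0.460 M⁻² s⁻¹)
    2 partner → self-condensation product (k = 5.80 × 10⁻⁴ M⁻¹ s⁻¹)
    partner + free catalyst → spent catalyst (k = 0.0230 M⁻¹ s⁻¹)
    partner → decomposed reagent (k = 7.80 × 10⁻⁴ s⁻¹)

At 12.0 min the free catalyst in the flask stood at 8.45 % of its charge, with spent catalyst at 91.6 %. The flask's own result makes N 17.9. Its neighbour held the same charges except for 0.0030 M of free catalyst, so that N promised c = 8.15 %. The neighbour reached 9.23 %, which is 20.3 turnovers per catalyst charged.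

The earlier runs and the new flask come from a simulation for an exercise, noise included.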